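**Retrosynthetic overview**
1. Target 13 ← Paal–Knorr cyclodehydration of methyl 3,6-dioxodocosanoate 12, released from its C6 dioxolane 11. The furan is the only ring and is formed last.
2. 11 ← decarboxylative (Masamune-type) Claisen condensation of the acyl imidazolide of ketal acid 6 with the magnesium enolate of methyl malonate from 7. This makes the key C2–C3 bond.
3. 6 ← ketalisation, then saponification, of methyl 4-oxoicosanoate 4.
4. 4 ← Fe(acac)3-catalysed acylation of hexadecylmagnesium bromide (from 1) with methyl succinyl chloride 2.

Assumption: the target has no stereocentre and no stereogenic double bond, so it is achiral and no stereocontrol is needed.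

**Step 1**
Reactants: 1 1-bromohexadecane; 2 methyl 4-chloro-4-oxobutanoate
Product: 4 methyl 4-oxoicosanoate, via hexadecylmagnesium bromide 3 (not isolated)
Conditions: 1 (1.1 equiv), Mg turnings, BrCH2CH2Br (cat.), THF, 50 °C; then add to 2 (1.0 equiv), Fe(acac)3 (3 mol %), THF, −78 °C, 30 min; aq NH4Cl
Reagents that add atoms: none
Why: The Fe(acac)3-catalysed Grignard–acid chloride cross-coupling (ketone synthesis by acylation) is much faster at −78 °C than addition to the methyl ester or to the product ketone, and no stereocentre is formed.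

**Step 2**
Reactants: 4 methyl 4-oxoicosanoate
Product: 5 methyl 3-(2-hexadecyl-1,3-dioxolan-2-yl)propanoate
Conditions: HOCH2CH2OH (4 equiv), pTsOH·H2O (5 mol %), toluene, reflux, Dean–Stark
Reagents that add atoms: ethylene glycol, OCCO
Why: Acid-catalysed ketalisation driven by azeotropic removal of water masks the ketone (as routinely done for levulinate esters) so that it cannot interfere with carboxyl activation and enolate chemistry later, and the ketal carbon is not stereogenic.

**Step 3**
Reactants: 5 methyl 3-(2-hexadecyl-1,3-dioxolan-2-yl)propanoate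
Product: 6 3-(2-hexadecyl-1,3-dioxolan-2-yl)propanoic acid
Conditions: LiOH·H2O (3 equiv), THF–MeOH–H2O (3:1:1), 40 °C; then cold 1 M HCl to pH 4 at 0 °C, immediate extraction
Reagents that add atoms: lithium hydroxide (LiOH), [Li+].[OH-]
Why: Ester saponification is irreversible under basic conditions that leave the dioxolane untouched, any 2-hydroxyethyl ester formed by transesterification in step 2 converges on the same acid, and no stereocentre is formed.

**Step 4**
Reactants: 6 3-(2-hexadecyl-1,3-dioxolan-2-yl)propanoic acid; 7 potassium methyl malonate (KO2CCH2CO2Me)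
Product: 11 methyl 5-(2-hexadecyl-1,3-dioxolan-2-yl)-3-oxopentanoate, via acyl imidazolide 8 (not isolated), via chloromagnesium methyl malonate 9 (not isolated), via acylmalonate half-ester 10 (not isolated)
Conditions: 6, CDI (1.2 equiv), THF, rt, 2 h; then add to 7 (2.0 equiv), MgCl2 (2.5 equiv), Et3N (3 equiv) premixed in MeCN–THF, rt → 40 °C, 16 h; cold 0.5 M HCl work-up
Reagents that add atoms: none
Why: In this Masamune–Brooks decarboxylative Claisen condensation the chelated magnesium malonate enolate is C-acylated by the acyl imidazolide under near-neutral conditions that the ketal tolerates, loss of CO2 on work-up makes the condensation irreversible, and the labile centre of 10 disappears on decarboxylation.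

**Step 5**
Reactants: 11 methyl 5-(2-hexadecyl-1,3-dioxolan-2-yl)-3-oxopentanoate
Product: 13 methyl 2-(5-hexadecylfuran-2-yl)acetate, via methyl 3,6-dioxodocosanoate 12 (not isolated)
Conditions: pTsOH·H2O (0.2 equiv), acetone–H2O (20:1), 50 °C; then solvent swap to toluene, 4 Å MS, 90 °C
Reagents that add atoms: none
Why: Acid hydrolysis frees the C6 ketone and the resulting 1,4-diketone undergoes Paal–Knorr cyclodehydration, driven by aromatisation to the 2,5-disubstituted furan, with no stereocentre present in the achiral product.

**Compound list**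
1 | 1-bromohexadecane | CCCCCCCCCCCCCCCCBr | starting material
2 | methyl 4-chloro-4-oxobutanoate (methyl succinyl chloride) | COC(=O)CCC(=O)Cl | starting material
3 | hexadecylmagnesium bromide (C16H33MgBr) | CCCCCCCCCCCCCCCC[Mg]Br | intermediate (not isolated)
4 | methyl 4-oxoicosanoate | CCCCCCCCCCCCCCCCC(=O)CCC(=O)OC | intermediate
5 | methyl 3-(2-hexadecyl-1,3-dioxolan-2-yl)propanoate | CCCCCCCCCCCCCCCCC1(CCC(=O)OC)OCCO1 | intermediate
6 | 3-(2-hexadecyl-1,3-dioxolan-2-yl)propanoic acid | CCCCCCCCCCCCCCCCC1(CCC(=O)O)OCCO1 | intermediate
7 | potassium methyl malonate (KO2CCH2CO2Me) | COC(=O)CC(=O)[O-].[K+] | starting material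
8 | 1-[3-(2-hexadecyl-1,3-dioxolan-2-yl)propanoyl]-1H-imidazole (acyl imidazolide) | CCCCCCCCCCCCCCCCC1(CCC(=O)n2ccnc2)OCCO1 | intermediate (not isolated)
9 | chloromagnesium methyl malonate (ClMgO2CCH2CO2Me) | COC(=O)CC(=O)[O-].[Mg+2].[Cl-] | intermediate (not isolated)
10 | 5-(2-hexadecyl-1,3-dioxolan-2-yl)-2-(methoxycarbonyl)-3-oxopentanoic acid (acylmalonate half-ester; present as its magnesium chelate, drawn as the free acid; C2 racemic and labile) | CCCCCCCCCCCCCCCCC1(CCC(=O)C(C(=O)OC)C(=O)O)OCCO1 | intermediate (not isolated)
11 | methyl 5-(2-hexadecyl-1,3-dioxolan-2-yl)-3-oxopentanoate | CCCCCCCCCCCCCCCCC1(CCC(=O)CC(=O)OC)OCCO1 | intermediate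
12 | methyl 3,6-dioxodocosanoate | CCCCCCCCCCCCCCCCC(=O)CCC(=O)CC(=O)OC | intermediate (not isolated)
13 | methyl 2-(5-hexadecylfuran-2-yl)acetate | CCCCCCCCCCCCCCCCc1ccc(CC(=O)OC)o1 | target

**Totals**
Total step count: 5. Longest linear sequence: 5 steps (1 → 4 → 5 → 6 → 11 → 13).

**Steps most likely to fail, with fallbacks**

Step 1 (acylation of the Grignard reagent). The risks are over-addition to the ketone or ester and Wurtz-type homocoupling of the long-chain Grignard reagent. The fallback sets out from 2 and comes back to the route at 4. Compound 2 is treated with MeNHOMe·HCl and K2CO3 in CH2Cl2–H2O at 0 °C to give the Weinreb amide methyl 4-[methoxy(methyl)amino]-4-oxobutanoate F1. Grignard reagent 3 (1.05 equiv, made from 1 as before) is then added in THF at −40 → 0 °C. The amide reacts ahead of the methyl ester, and the stable magnesium chelate of the tetrahedral adduct prevents a second addition. Aqueous acidic work-up releases 4 without any iron catalysis.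

Step 4 (key Claisen condensation). The risks are incomplete C-acylation, poor solubility of the long-chain imidazolide in MeCN, and O-acylation. The fallback sets out from 6 and comes back to the route at 11. Acid 6 is activated with CDI and coupled with MeNHOMe·HCl in CH2Cl2 at rt to give 3-(2-hexadecyl-1,3-dioxolan-2-yl)-N-methoxy-N-methylpropanamide F2. F2 is then acylated onto the preformed lithium enolate of methyl acetate (LiCH2CO2Me, from methyl acetate and LiN(iPr)2, 3 equiv, THF, −78 → −20 °C). This is a crossed Claisen-type condensation in which the chelated adduct cannot over-react. NH4Cl work-up gives 11.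

Step 5 (ketal removal and Paal–Knorr closure). The risks are intramolecular aldol or Knoevenagel closure of 12 to a cyclopentenone, and acid-promoted ring-opening or oligomerisation of the furan. The fallback sets out from 4 and comes back to the route at 13, and never exposes a 1,4-diketone to acid.
- Ketone 4 is reduced with NaBH4 in MeOH at 0 °C to racemic methyl 4-hydroxyicosanoate F3.
- F3 lactonises with catalytic pTsOH·H2O in toluene at 60 °C to racemic 5-hexadecyloxolan-2-one F4.
- LiCH2CO2Me (2.2 equiv, THF, −78 °C) adds to the lactone carbonyl in a Claisen-type acylation to give the lactol methyl 2-(5-hexadecyl-2-hydroxyoxolan-2-yl)acetate F5, a diastereomer mixture in equilibrium with the open hydroxy keto ester.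
- Catalytic CF3CO2H in CH2Cl2 dehydrates F5 to the vinylogous carbonate methyl (2E)-2-(5-hexadecyloxolan-2-ylidene)acetate F6 (racemic).
- DDQ (1.2 equiv, 1,4-dioxane, 80 °C) dehydrogenates F6, and the resulting 2-alkylidene-2,5-dihydrofuran tautomerises to the aromatic furan 13. All transient stereocentres are erased in this last operation.

**Further compounds**
F1 | step 1 | methyl 4-[methoxy(methyl)amino]-4-oxobutanoate | COC(=O)CCC(=O)N(C)OC
F2 | step 4 | 3-(2-hexadecyl-1,3-dioxolan-2-yl)-N-methoxy-N-methylpropanamide | CCCCCCCCCCCCCCCCC1(CCC(=O)N(C)OC)OCCO1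
F3 | step 5 | methyl 4-hydroxyicosanoate (racemic) | CCCCCCCCCCCCCCCCC(O)CCC(=O)OC
F4 | step 5 | 5-hexadecyloxolan-2-one (racemic) | CCCCCCCCCCCCCCCCC1CCC(=O)O1
F5 | step 5 | methyl 2-(5-hexadecyl-2-hydroxyoxolan-2-yl)acetate (diastereomer mixture, racemic) | CCCCCCCCCCCCCCCCC1CCC(O)(CC(=O)OC)O1
F6 | step 5 | methyl (2E)-2-(5-hexadecyloxolan-2-ylidene)acetate (racemic) | COC(=O)/C=C1\CCC(CCCCCCCCCCCCCCCC)O1
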